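**Strategy.** Ring numbering: C1 carbonyl, C2 allyl-bearing, C4 quaternary, C5 methoxy-bearing. The strategy exploits the vinylogous methyl ester C5(OMe)=C6–C1=O of the dienone ring: C6–C1 is supplied by ketenylidenetriphenylphosphorane and C5–OMe is a methyl ester carbonyl that undergoes Wittig olefination. In one operation a (Z)-alkenylmagnesium centre at C2 adds to Ph3P=C=C=O (bond C1–C2) and the acyl ylide formed closes the ring on the ester (bond C5=C6). The precursor is an acyclic (Z)-iodoalkene methyl ester that already holds the quaternary C4 centre, set by Felkin–Anh addition to an α-keto ester, and the side-chain stereocentres from an Evans syn-aldol.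

Key step: step 9

Remark: the side chain is called C8 (CHMe) and C7 (aryl–CH–O). Compounds 6, 10 and 16 and hexamethylditin are taken as commercial.

**Step 1**
Reactants: 1 (R)-4-benzyl-3-propanoyl-1,3-oxazolidin-2-one; 2 3,4-dimethoxybenzaldehyde
Product: 3 (R)-4-benzyl-3-[(2R,3R)-3-(3,4-dimethoxyphenyl)-3-hydroxy-2-methylpropanoyl]-1,3-oxazolidin-2-one
Conditions: Bu2BOTf, iPr2NEt, CH2Cl2, −78 → 0 °C; then pH 7 buffer, MeOH, H2O2, 0 °C
Reagents that add atoms: none
Why: Evans syn-aldol reaction in which the (Z)-boron enolate reacts through a chair Zimmerman–Traxler transition state on the face left open by the benzyl group of the auxiliary, which should set C8 (R) and C7 (R) as the syn pair.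

**Step 2**
Reactants: 3 (R)-4-benzyl-3-[(2R,3R)-3-(3,4-dimethoxyphenyl)-3-hydroxy-2-methylpropanoyl]-1,3-oxazolidin-2-one
Product: 4 (2R,3R)-3-(3,4-dimethoxyphenyl)-3-hydroxy-N-methoxy-N,2-dimethylpropanamide
Conditions: MeNH(OMe)·HCl, AlMe3, CH2Cl2, −20 → 0 °C
Reagents that add atoms: N,O-dimethylhydroxylamine hydrochloride, CNOC.Cl
Why: Aluminium amide transamidation of the imide, in which the free β-hydroxyl directs attack to the exocyclic acyl group, should release the auxiliary and leave both stereocentres untouched.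

**Step 3**
Reactants: 4 (2R,3R)-3-(3,4-dimethoxyphenyl)-3-hydroxy-N-methoxy-N,2-dimethylpropanamide
Product: 5 (2R,3R)-3-[(tert-butyldimethylsilyl)oxy]-3-(3,4-dimethoxyphenyl)-N-methoxy-N,2-dimethylpropanamide
Conditions: TBSOTf, 2,6-lutidine, CH2Cl2, −78 → 0 °C
Reagents that add atoms: tert-butyldimethylsilyl triflate, CC(C)(C)[Si](C)(C)OS(=O)(=O)C(F)(F)F
Why: Silylation of the secondary benzylic alcohol gives a non-chelating ether that survives the organolithium steps and keeps the later ketone addition under Felkin–Anh control.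

**Step 4**
Reactants: 5 (2R,3R)-3-[(tert-butyldimethylsilyl)oxy]-3-(3,4-dimethoxyphenyl)-N-methoxy-N,2-dimethylpropanamide; 6 methyl vinyl ether
Product: 8 (4R,5R)-5-[(tert-butyldimethylsilyl)oxy]-5-(3,4-dimethoxyphenyl)-2-methoxy-4-methylpent-1-en-3-one, via 1-methoxyvinyllithium 7 (not isolated)
Conditions: 6, t-BuLi, THF, −78 → 0 °C; then 5, −78 °C; aq. NH4Cl
Reagents that add atoms: none
Why: Acyl substitution of the N-methoxy-N-methylamide by the acyl anion equivalent 7 (α-lithiation of the enol ether) stops at the chelated tetrahedral intermediate, so a single addition should give the α-methoxy enone without epimerisation at C8.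

**Step 5**
Reactants: 8 (4R,5R)-5-[(tert-butyldimethylsilyl)oxy]-5-(3,4-dimethoxyphenyl)-2-methoxy-4-methylpent-1-en-3-one
Product: 9 methyl (3R,4R)-4-[(tert-butyldimethylsilyl)oxy]-4-(3,4-dimethoxyphenyl)-3-methyl-2-oxobutanoate
Conditions: O3 (to consumption of 8), CH2Cl2, −78 °C; then Me2S, −78 → 23 °C
Reagents that add atoms: ozone, [O-][O+]=O
Why: Ozonolysis cleaves the enol ether C=C much faster than it attacks the dimethoxyarene, which turns C(OMe)=CH2 into CO2Me and should give the α-keto methyl ester whose methoxy group later becomes the ring OMe at C5.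

**Step 6**
Reactants: 10 pent-1-en-4-yne
Product: 11 (Z)-1,2-bis(trimethylstannyl)penta-1,4-diene
Conditions: Me3SnSnMe3, Pd(PPh3)4 (cat.), THF, 65 °C, sealed tube
Reagents that add atoms: hexamethylditin, C[Sn](C)(C)[Sn](C)(C)C
Why: Palladium-catalysed distannation adds the Sn–Sn bond cis across the terminal alkyne and should give the (Z)-1,2-distannylalkene while the isolated alkene stays inert.

**Step 7**
Reactants: 9 methyl (3R,4R)-4-[(tert-butyldimethylsilyl)oxy]-4-(3,4-dimethoxyphenyl)-3-methyl-2-oxobutanoate; 11 (Z)-1,2-bis(trimethylstannyl)penta-1,4-diene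
Product: 14 methyl (2S,3R,4R)-4-[(tert-butyldimethylsilyl)oxy]-4-(3,4-dimethoxyphenyl)-2-hydroxy-2-[(1Z)-2-iodopenta-1,4-dien-1-yl]-3-methylbutanoate, via lithiated stannyldiene 12 (not isolated), via stannyl carbinol 13 (not isolated)
Conditions: 11, MeLi, THF, −78 °C; then 9, −78 °C; then AcOH, I2, −78 → 0 °C; aq. Na2S2O3
Reagents that add atoms: iodine, II
Why: Tin–lithium exchange at the less hindered terminal stannyl group gives the (Z)-alkenyllithium with retention; it adds to the ketone of the α-keto ester under Felkin–Anh control (C7-bearing group anti to the bulky nucleophile, attack past the C8 hydrogen, non-chelating silyl ether), which should set the C4 configuration of the target (descriptor S here only because of the heavy atom on the alkene), and iododestannylation with retention then gives the (Z)-iodoalkene.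

**Step 8**
Reactants: 14 methyl (2S,3R,4R)-4-[(tert-butyldimethylsilyl)oxy]-4-(3,4-dimethoxyphenyl)-2-hydroxy-2-[(1Z)-2-iodopenta-1,4-dien-1-yl]-3-methylbutanoate
Product: 15 methyl (2S,3R,4R)-4-[(tert-butyldimethylsilyl)oxy]-4-(3,4-dimethoxyphenyl)-2-[(1Z)-2-iodopenta-1,4-dien-1-yl]-2-methoxy-3-methylbutanoate
Conditions: MeOTf, 2,6-di-tert-butyl-4-methylpyridine, CH2Cl2, 23 → 40 °C
Reagents that add atoms: methyl triflate, COS(=O)(=O)C(F)(F)F
Why: O-Methylation of the hindered tertiary alcohol with methyl triflate and a non-nucleophilic pyridine base (SN2 at methyl) needs no alkoxide and so should avoid 1,5-migration of the silyl group.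

**Step 9**
Reactants: 15 methyl (2S,3R,4R)-4-[(tert-butyldimethylsilyl)oxy]-4-(3,4-dimethoxyphenyl)-2-[(1Z)-2-iodopenta-1,4-dien-1-yl]-2-methoxy-3-methylbutanoate; 16 ketenylidenetriphenylphosphorane
Product: 19 (4R)-4-[(1R,2R)-1-[(tert-butyldimethylsilyl)oxy]-1-(3,4-dimethoxyphenyl)propan-2-yl]-4,5-dimethoxy-2-(prop-2-en-1-yl)cyclohexa-2,5-dien-1-one, via alkenylmagnesium chloride 17 (not isolated), via acyl ylide 18 (not isolated)
Conditions: iPrMgCl·LiCl, THF, −40 °C; then 16, −40 → 0 °C; AcOH (1 equiv); solvent switch to toluene, 110 °C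
Reagents that add atoms: none
Why: Proposed new method: iodine–magnesium exchange should give the configurationally stable (Z)-alkenylmagnesium 17, which adds to the electrophilic central carbon of Ph3P=C=C=O to form the C1–C2 bond, and C-protonation of the magnesium ylide-enolate gives the neutral acyl ylide 18. On heating, the ylide carbon C6 attacks the methyl ester carbonyl C5 (6-exo-trig) and the oxaphosphetane collapses to the C5=C6 enol ether and Ph3P=O, so the ring closes by an intramolecular Wittig olefination. The closest known reactions are the addition of α-hydroxy and α-amino esters to Ph3P=C=C=O followed by intramolecular Wittig olefination of the ester (tetronates, tetramates) and the ester olefination by acyl ylides used for chromones; new here are the carbon nucleophile and the carbocyclic ring. No stereocentre is formed: C4, C7 and C8 are spectators, and the Z geometry of C2=C3 fixed in 15 holds C1 and C5 cis for closure. The step needs exchange and addition to the ylide to outrun attack of the alkenylmagnesium on its own ester (a strained four-membered closure, slow at −40 °C) and olefination to beat acyl substitution at C5, which protonation to the neutral ylide before heating should secure. Because the C5 methoxy group is the ester's own, the vinylogous ester should form as a single regioisomer.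

**Step 10**
Reactants: 19 (4R)-4-[(1R,2R)-1-[(tert-butyldimethylsilyl)oxy]-1-(3,4-dimethoxyphenyl)propan-2-yl]-4,5-dimethoxy-2-(prop-2-en-1-yl)cyclohexa-2,5-dien-1-one
Product: 20 (4R)-4-[(1R,2R)-1-(3,4-dimethoxyphenyl)-1-hydroxypropan-2-yl]-4,5-dimethoxy-2-(prop-2-en-1-yl)cyclohexa-2,5-dien-1-one
Conditions: HF·pyridine, pyridine, THF, 0 → 23 °C
Reagents that add atoms: none
Why: Buffered fluoride cleavage of the silyl ether is mild enough to spare the vinylogous ester and the tertiary methyl ether and does not generate a free C7 alkoxide that could fragment the side chain.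

**Step 11**
Reactants: 20 (4R)-4-[(1R,2R)-1-(3,4-dimethoxyphenyl)-1-hydroxypropan-2-yl]-4,5-dimethoxy-2-(prop-2-en-1-yl)cyclohexa-2,5-dien-1-one
Product: 21 (1R,2R)-1-(3,4-dimethoxyphenyl)-2-[(1R)-1,2-dimethoxy-4-oxo-5-(prop-2-en-1-yl)cyclohexa-2,5-dien-1-yl]propyl acetate
Conditions: Ac2O, pyridine, DMAP (cat.), CH2Cl2, 0 → 23 °C
Reagents that add atoms: acetic anhydride, CC(=O)OC(C)=O
Why: DMAP-catalysed acylation of the secondary benzylic alcohol does not break the C7–O bond, so the acetate should form with retention.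

**Compound list**
1 | (R)-4-benzyl-3-propanoyl-1,3-oxazolidin-2-one | CCC(=O)N1[C@H](Cc2ccccc2)COC1=O | starting material
2 | 3,4-dimethoxybenzaldehyde | COc1ccc(C=O)cc1OC | starting material
3 | (R)-4-benzyl-3-[(2R,3R)-3-(3,4-dimethoxyphenyl)-3-hydroxy-2-methylpropanoyl]-1,3-oxazolidin-2-one | O=C([C@H](C)[C@@H](O)c1ccc(OC)c(OC)c1)N1[C@H](Cc2ccccc2)COC1=O | intermediate
4 | (2R,3R)-3-(3,4-dimethoxyphenyl)-3-hydroxy-N-methoxy-N,2-dimethylpropanamide | CON(C)C(=O)[C@H](C)[C@@H](O)c1ccc(OC)c(OC)c1 | intermediate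
5 | (2R,3R)-3-[(tert-butyldimethylsilyl)oxy]-3-(3,4-dimethoxyphenyl)-N-methoxy-N,2-dimethylpropanamide | CON(C)C(=O)[C@H](C)[C@@H](O[Si](C)(C)C(C)(C)C)c1ccc(OC)c(OC)c1 | intermediate
6 | methyl vinyl ether | COC=C | starting material
7 | 1-methoxyvinyllithium | [Li]C(=C)OC | intermediate
8 | (4R,5R)-5-[(tert-butyldimethylsilyl)oxy]-5-(3,4-dimethoxyphenyl)-2-methoxy-4-methylpent-1-en-3-one | C=C(OC)C(=O)[C@H](C)[C@@H](O[Si](C)(C)C(C)(C)C)c1ccc(OC)c(OC)c1 | intermediate
9 | methyl (3R,4R)-4-[(tert-butyldimethylsilyl)oxy]-4-(3,4-dimethoxyphenyl)-3-methyl-2-oxobutanoate | COC(=O)C(=O)[C@H](C)[C@@H](O[Si](C)(C)C(C)(C)C)c1ccc(OC)c(OC)c1 | intermediate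
10 | pent-1-en-4-yne | C#CCC=C | starting material
11 | (Z)-1,2-bis(trimethylstannyl)penta-1,4-diene | C=CC/C(=C/[Sn](C)(C)C)[Sn](C)(C)C | intermediate
12 | (Z)-1-lithio-2-(trimethylstannyl)penta-1,4-diene | C=CC/C(=C/[Li])[Sn](C)(C)C | intermediate
13 | methyl (2S,3R,4R)-4-[(tert-butyldimethylsilyl)oxy]-4-(3,4-dimethoxyphenyl)-2-hydroxy-3-methyl-2-[(1Z)-2-(trimethylstannyl)penta-1,4-dien-1-yl]butanoate | C=CC/C([Sn](C)(C)C)=C/[C@@](O)([C@H](C)[C@@H](O[Si](C)(C)C(C)(C)C)c1ccc(OC)c(OC)c1)C(=O)OC | intermediate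
14 | methyl (2S,3R,4R)-4-[(tert-butyldimethylsilyl)oxy]-4-(3,4-dimethoxyphenyl)-2-hydroxy-2-[(1Z)-2-iodopenta-1,4-dien-1-yl]-3-methylbutanoate | C=CC/C(I)=C/[C@@](O)([C@H](C)[C@@H](O[Si](C)(C)C(C)(C)C)c1ccc(OC)c(OC)c1)C(=O)OC | intermediate
15 | methyl (2S,3R,4R)-4-[(tert-butyldimethylsilyl)oxy]-4-(3,4-dimethoxyphenyl)-2-[(1Z)-2-iodopenta-1,4-dien-1-yl]-2-methoxy-3-methylbutanoate | C=CC/C(I)=C/[C@@](OC)([C@H](C)[C@@H](O[Si](C)(C)C(C)(C)C)c1ccc(OC)c(OC)c1)C(=O)OC | intermediate
16 | ketenylidenetriphenylphosphorane | O=C=C=P(c1ccccc1)(c1ccccc1)c1ccccc1 | starting material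
17 | (Z)-alkenylmagnesium chloride derived from 15 (MgCl in place of I, LiCl complex) | C=CC/C([Mg]Cl)=C/[C@@](OC)([C@H](C)[C@@H](O[Si](C)(C)C(C)(C)C)c1ccc(OC)c(OC)c1)C(=O)OC | intermediate
18 | methyl (2R,3R,4R)-4-[(tert-butyldimethylsilyl)oxy]-4-(3,4-dimethoxyphenyl)-2-methoxy-3-methyl-2-[(1Z)-2-[(triphenyl-λ5-phosphanylidene)acetyl]penta-1,4-dien-1-yl]butanoate | C=CC/C(C(=O)C=P(c1ccccc1)(c1ccccc1)c1ccccc1)=C/[C@@](OC)([C@H](C)[C@@H](O[Si](C)(C)C(C)(C)C)c1ccc(OC)c(OC)c1)C(=O)OC | intermediate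
19 | (4R)-4-[(1R,2R)-1-[(tert-butyldimethylsilyl)oxy]-1-(3,4-dimethoxyphenyl)propan-2-yl]-4,5-dimethoxy-2-(prop-2-en-1-yl)cyclohexa-2,5-dien-1-one | C=CCC1=C[C@@](OC)([C@H](C)[C@@H](O[Si](C)(C)C(C)(C)C)c2ccc(OC)c(OC)c2)C(OC)=CC1=O | intermediate
20 | (4R)-4-[(1R,2R)-1-(3,4-dimethoxyphenyl)-1-hydroxypropan-2-yl]-4,5-dimethoxy-2-(prop-2-en-1-yl)cyclohexa-2,5-dien-1-one | C=CCC1=C[C@@](OC)([C@H](C)[C@@H](O)c2ccc(OC)c(OC)c2)C(OC)=CC1=O | intermediate
21 | (1R,2R)-1-(3,4-dimethoxyphenyl)-2-[(1R)-1,2-dimethoxy-4-oxo-5-(prop-2-en-1-yl)cyclohexa-2,5-dien-1-yl]propyl acetate (CNP0159267.1) | C=CCC1=C[C@@](OC)([C@H](C)[C@@H](OC(C)=O)c2ccc(OC)c(OC)c2)C(OC)=CC1=O | target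

**Count.** Total step count: 11. Longest linear sequence: 10 steps (steps 1–5 and 7–11; step 6 is a one-step side branch).

**Steps most likely to fail**

Step 9 (Proposed new method). What may go wrong:
- the alkenylmagnesium acylates itself at the neighbouring ester before it meets the ylide;
- the organomagnesium adds too slowly to Ph3P=C=C=O;
- the hindered ester undergoes acyl substitution (loss of methoxide) in place of olefination.

The fallback sets out from 15 and uses known reactions only. Stille coupling of 15 with tributyl(1-ethoxyvinyl)stannane under Pd(PPh3)4 catalysis gives methyl (2R,3R,4R)-4-[(tert-butyldimethylsilyl)oxy]-4-(3,4-dimethoxyphenyl)-2-[(1Z)-2-(1-ethoxyethenyl)penta-1,4-dien-1-yl]-2-methoxy-3-methylbutanoate F1. Mild acid hydrolysis of the enol ether gives the methyl ketone, methyl (2R,3R,4R)-2-[(1Z)-2-acetylpenta-1,4-dien-1-yl]-4-[(tert-butyldimethylsilyl)oxy]-4-(3,4-dimethoxyphenyl)-2-methoxy-3-methylbutanoate F2. Dieckmann-type cyclisation of its kinetic lithium enolate (LiHMDS, THF, −78 → 0 °C) onto the ester gives (6R)-6-[(1R,2R)-1-[(tert-butyldimethylsilyl)oxy]-1-(3,4-dimethoxyphenyl)propan-2-yl]-6-methoxy-4-(prop-2-en-1-yl)cyclohex-4-ene-1,3-dione F3. O-Methylation with trimethylsilyldiazomethane in methanol gives 19, where the route is rejoined. The regioisomeric enol ether is expected as a by-product and would be removed by chromatography.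

Step 7. What may go wrong:
- poor facial selectivity in the ketone addition, if the 1,3-influence of the silyloxy group works against Felkin–Anh control;
- enolisation of the α-keto ester by the basic alkenyllithium;
- unselective tin–lithium exchange.

The fallback sets out from 9 and puts C4 under reagent control. Addition of pent-1-en-4-yne (10) mediated by Zn(OTf)2, Et3N and a chiral amino alcohol ligand gives methyl (2S,3R,4R)-4-[(tert-butyldimethylsilyl)oxy]-4-(3,4-dimethoxyphenyl)-2-hydroxy-3-methyl-2-(pent-4-en-1-yn-1-yl)butanoate F4. Trans-hydrosilylation with Et3SiH and [Cp*Ru(MeCN)3]PF6, which places silicon on the alkyne carbon distal to the free hydroxyl, gives methyl (2S,3R,4R)-4-[(tert-butyldimethylsilyl)oxy]-4-(3,4-dimethoxyphenyl)-2-hydroxy-3-methyl-2-[(1Z)-2-(triethylsilyl)penta-1,4-dien-1-yl]butanoate F5. Iododesilylation with N-iodosuccinimide in hexafluoroisopropanol (retention) returns to 14.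

Step 8. What may go wrong: the hindered tertiary hydroxyl alkylates slowly, and forcing conditions cause silyl migration or loss. The fallback sets out from 9 and installs the methyl group at the alkoxide stage. The lithium alkoxide formed when 12 adds to 9 is trapped in the same flask with MeOTf at −78 °C, before any silyl migration, to give methyl (2S,3R,4R)-4-[(tert-butyldimethylsilyl)oxy]-4-(3,4-dimethoxyphenyl)-2-methoxy-3-methyl-2-[(1Z)-2-(trimethylstannyl)penta-1,4-dien-1-yl]butanoate F6. Iododestannylation with I2 then returns to 15.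

**Further compounds**
F1 | step 9 | methyl (2R,3R,4R)-4-[(tert-butyldimethylsilyl)oxy]-4-(3,4-dimethoxyphenyl)-2-[(1Z)-2-(1-ethoxyethenyl)penta-1,4-dien-1-yl]-2-methoxy-3-methylbutanoate | C=CC/C(C(=C)OCC)=C/[C@@](OC)([C@H](C)[C@@H](O[Si](C)(C)C(C)(C)C)c1ccc(OC)c(OC)c1)C(=O)OC
F2 | step 9 | methyl (2R,3R,4R)-2-[(1Z)-2-acetylpenta-1,4-dien-1-yl]-4-[(tert-butyldimethylsilyl)oxy]-4-(3,4-dimethoxyphenyl)-2-methoxy-3-methylbutanoate | C=CC/C(C(C)=O)=C/[C@@](OC)([C@H](C)[C@@H](O[Si](C)(C)C(C)(C)C)c1ccc(OC)c(OC)c1)C(=O)OC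
F3 | step 9 | (6R)-6-[(1R,2R)-1-[(tert-butyldimethylsilyl)oxy]-1-(3,4-dimethoxyphenyl)propan-2-yl]-6-methoxy-4-(prop-2-en-1-yl)cyclohex-4-ene-1,3-dione | C=CCC1=C[C@@](OC)([C@H](C)[C@@H](O[Si](C)(C)C(C)(C)C)c2ccc(OC)c(OC)c2)C(=O)CC1=O
F4 | step 7 | methyl (2S,3R,4R)-4-[(tert-butyldimethylsilyl)oxy]-4-(3,4-dimethoxyphenyl)-2-hydroxy-3-methyl-2-(pent-4-en-1-yn-1-yl)butanoate | C=CCC#C[C@@](O)([C@H](C)[C@@H](O[Si](C)(C)C(C)(C)C)c1ccc(OC)c(OC)c1)C(=O)OC
F5 | step 7 | methyl (2S,3R,4R)-4-[(tert-butyldimethylsilyl)oxy]-4-(3,4-dimethoxyphenyl)-2-hydroxy-3-methyl-2-[(1Z)-2-(triethylsilyl)penta-1,4-dien-1-yl]butanoate | C=CC/C([Si](CC)(CC)CC)=C/[C@@](O)([C@H](C)[C@@H](O[Si](C)(C)C(C)(C)C)c1ccc(OC)c(OC)c1)C(=O)OC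
F6 | step 8 | methyl (2S,3R,4R)-4-[(tert-butyldimethylsilyl)oxy]-4-(3,4-dimethoxyphenyl)-2-methoxy-3-methyl-2-[(1Z)-2-(trimethylstannyl)penta-1,4-dien-1-yl]butanoate | C=CC/C([Sn](C)(C)C)=C/[C@@](OC)([C@H](C)[C@@H](O[Si](C)(C)C(C)(C)C)c1ccc(OC)c(OC)c1)C(=O)OC
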